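The enantiomer of the iodane that gives the (R)-product is used in step 4 (either is accessible from the corresponding methyl lactate); it is made from the catalogue aryl iodide with peracetic acid and is not counted as a step.

## Retrosynthetic overview

1. No carbocycle is built: the six-membered ring is the arene of 2,5-dimethylresorcinol (1), and the chain comes intact from (2E,6E)-farnesol (2).
2. C(aryl)–farnesyl by Friedel–Crafts allylation of 1 with 2 (gives 3); C–CO2H by ortho-carboxylation (gives 4).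
3. The only ring formed is a temporary dioxasilinone, a di-tert-butylsilylene across CO2H and its neighbouring OH (5), which also shields the wrong ortho carbon.
4. Key disconnection, C(quaternary)–CH3: the phenol carbon is made electrophilic as an O-bound aryl-λ3-iodane (6) and takes the methyl of Me2Zn, which dearomatizes the ring and sets the stereocentre (7). Methyl rather than farnesyl is delivered as the nucleophile because an allyl nucleophile would react with allylic transposition and lose the 2E geometry.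
5. Fluoride removes the silylene to give the target (8).

## Route

Step 1
Reactants: 1 2,5-dimethylbenzene-1,3-diol; 2 (2E,6E)-farnesol
Product: 3 2,5-dimethyl-4-[(2E,6E)-3,7,11-trimethyldodeca-2,6,10-trien-1-yl]benzene-1,3-diol
Conditions: 1 (3 equiv), acidic Al2O3, ClCH2CH2Cl, 80 °C
Reagents that add atoms: none
Why: Friedel–Crafts allylation (alumina-promoted ortho-allylation of a resorcinol with an allylic alcohol): the two free positions of 1 are equivalent, the farnesyl cation is captured at its primary terminus so the chain stays linear and 2E,6E, and excess 1 limits dialkylation.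

Step 2
Reactants: 3 2,5-dimethyl-4-[(2E,6E)-3,7,11-trimethyldodeca-2,6,10-trien-1-yl]benzene-1,3-diol
Product: 4 2,4-dihydroxy-3,6-dimethyl-5-[(2E,6E)-3,7,11-trimethyldodeca-2,6,10-trien-1-yl]benzoic acid
Conditions: MeOMgOCO2Me (2 M in DMF, 8 equiv), 125 °C, N2; then ice-cold 2 M HCl
Reagents that add atoms: methyl magnesium carbonate, COC(=O)O[Mg]OC
Why: Kolbe–Schmitt-type ortho-carboxylation with Stiles' reagent through a magnesium phenoxide chelate; the only ring C–H left is ortho to a hydroxyl, and the basic, non-oxidising medium leaves the triene untouched.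

Step 3
Reactants: 4 2,4-dihydroxy-3,6-dimethyl-5-[(2E,6E)-3,7,11-trimethyldodeca-2,6,10-trien-1-yl]benzoic acid
Product: 5 2,2-di-tert-butyl-7-hydroxy-5,8-dimethyl-6-[(2E,6E)-3,7,11-trimethyldodeca-2,6,10-trien-1-yl]-4H-1,3,2-benzodioxasilin-4-one
Conditions: t-Bu2Si(OTf)2 (1.05 equiv), 2,6-lutidine (2.5 equiv), CH2Cl2, –20 → 0 °C
Reagents that add atoms: di-tert-butylsilyl bis(trifluoromethanesulfonate), CC(C)(C)[Si](OS(=O)(=O)C(F)(F)F)(OS(=O)(=O)C(F)(F)F)C(C)(C)C
Why: Silylene protection: the bis-triflate bridges the carboxylic acid and its ortho hydroxyl in a six-membered ring, which masks both acidic groups, leaves the other phenol free and places two tert-butyl groups beside the ortho carbon that must not react in step 4.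

Step 4
Reactants: 5 2,2-di-tert-butyl-7-hydroxy-5,8-dimethyl-6-[(2E,6E)-3,7,11-trimethyldodeca-2,6,10-trien-1-yl]-4H-1,3,2-benzodioxasilin-4-one
Product: 7 (6R)-2,2-di-tert-butyl-5,6,8-trimethyl-6-[(2E,6E)-3,7,11-trimethyldodeca-2,6,10-trien-1-yl]-6H-1,3,2-benzodioxasilin-4,7-dione, via acetoxy[2,6-bis(2-methoxy-1-methyl-2-oxoethoxy)phenyl](aryloxy)-λ3-iodane of 5 (iodine on the 7-oxygen) 6 (not isolated)
Conditions: C2-symmetric ArI(OAc)2 [Ar = 2,6-bis(1-methoxycarbonylethoxy)phenyl] (1.1 equiv, enantiomer chosen for the 6R configuration of 7), CH2Cl2, –78 °C; then Me2Zn (2.5 equiv, toluene), –78 → –40 °C; aq NH4Cl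
Reagents that add atoms: dimethylzinc, C[Zn]C; the λ3-iodane (its atoms stay only in 6), CC(=O)OI(OC(C)=O)c1c(OC(C)C(=O)OC)cccc1OC(C)C(=O)OC
Why: Proposed new method: ligand exchange gives the O-bound aryl-λ3-iodane 6, in which the phenol's ortho carbon has become an electrophile (phenoxenium/enolonium equivalent); methyl passes from zinc to the farnesyl-bearing ortho carbon as the aryl iodide leaves (SN2′-type), the other ortho carbon being shielded by the silylene and the para carbon carrying the acyl group, and the C2-symmetric lactate arms on iodine, which sits on the oxygen next to the reacting carbon, select the face and so set the (R) quaternary centre; closest known reaction types are the hypervalent-iodine umpolung α-alkylation of ketone enolates (enolonium species) with dialkylzincs and enantioselective phenol dearomatization with lactate-derived chiral aryl-λ3-iodanes.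

Step 5
Reactants: 7 (6R)-2,2-di-tert-butyl-5,6,8-trimethyl-6-[(2E,6E)-3,7,11-trimethyldodeca-2,6,10-trien-1-yl]-6H-1,3,2-benzodioxasilin-4,7-dione
Product: 8 (3R)-6-hydroxy-2,3,5-trimethyl-4-oxo-3-[(2E,6E)-3,7,11-trimethyldodeca-2,6,10-trien-1-yl]cyclohexa-1,5-diene-1-carboxylic acid
Conditions: HF·pyridine, pyridine, THF, 0 °C; pH 4 buffer
Reagents that add atoms: none
Why: Fluoride-mediated desilylation cleaves the silyl enol ether and the silyl ester together at 0 °C; no bond to the stereocentre is touched and the dienone and triene are inert to buffered HF.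

## Compound list

1 | 2,5-dimethylbenzene-1,3-diol | Cc1cc(O)c(C)c(O)c1 | starting material
2 | (2E,6E)-farnesol | CC(C)=CCC/C(C)=C/CC/C(C)=C/CO | starting material
3 | 2,5-dimethyl-4-[(2E,6E)-3,7,11-trimethyldodeca-2,6,10-trien-1-yl]benzene-1,3-diol | CC(C)=CCC/C(C)=C/CC/C(C)=C/Cc1c(C)cc(O)c(C)c1O | intermediate
4 | 2,4-dihydroxy-3,6-dimethyl-5-[(2E,6E)-3,7,11-trimethyldodeca-2,6,10-trien-1-yl]benzoic acid | CC(C)=CCC/C(C)=C/CC/C(C)=C/Cc1c(C)c(C(=O)O)c(O)c(C)c1O | intermediate
5 | 2,2-di-tert-butyl-7-hydroxy-5,8-dimethyl-6-[(2E,6E)-3,7,11-trimethyldodeca-2,6,10-trien-1-yl]-4H-1,3,2-benzodioxasilin-4-one | CC(C)=CCC/C(C)=C/CC/C(C)=C/Cc1c(C)c2C(=O)O[Si](C(C)(C)C)(C(C)(C)C)Oc2c(C)c1O | intermediate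
6 | acetoxy[2,6-bis(2-methoxy-1-methyl-2-oxoethoxy)phenyl](aryloxy)-λ3-iodane of 5, iodine on the 7-oxygen (one enantiomer; the iodane is drawn without stereodescriptors throughout) | CC(C)=CCC/C(C)=C/CC/C(C)=C/Cc1c(C)c2C(=O)O[Si](C(C)(C)C)(C(C)(C)C)Oc2c(C)c1OI(OC(C)=O)c1c(OC(C)C(=O)OC)cccc1OC(C)C(=O)OC | intermediate
7 | (6R)-2,2-di-tert-butyl-5,6,8-trimethyl-6-[(2E,6E)-3,7,11-trimethyldodeca-2,6,10-trien-1-yl]-6H-1,3,2-benzodioxasilin-4,7-dione | CC(C)=CCC/C(C)=C/CC/C(C)=C/C[C@@]1(C)C(=O)C(C)=C2O[Si](C(C)(C)C)(C(C)(C)C)OC(=O)C2=C1C | intermediate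
8 | (3R)-6-hydroxy-2,3,5-trimethyl-4-oxo-3-[(2E,6E)-3,7,11-trimethyldodeca-2,6,10-trien-1-yl]cyclohexa-1,5-diene-1-carboxylic acid | CC(C)=CCC/C(C)=C/CC/C(C)=C/C[C@@]1(C)C(=O)C(C)=C(O)C(C(=O)O)=C1C | target

## Step count and risks

Total steps: 5. Longest linear sequence: 5.

Step 4 is the most likely to fail. The methyl may be lost to iodine by reduction, a benzylic proton may be lost to give an o-quinone methide or chromene, the other ortho carbon may be attacked, or the ee may be low. The fallback sets out from 5 and comes back at 8, and gives up reagent control in favour of resolution. PhI(OAc)2 and Me2Zn under the same low-temperature protocol give racemic 2,2-di-tert-butyl-5,6,8-trimethyl-6-[(2E,6E)-3,7,11-trimethyldodeca-2,6,10-trien-1-yl]-6H-1,3,2-benzodioxasilin-4,7-dione F4. HF·pyridine then gives racemic 6-hydroxy-2,3,5-trimethyl-4-oxo-3-[(2E,6E)-3,7,11-trimethyldodeca-2,6,10-trien-1-yl]cyclohexa-1,5-diene-1-carboxylic acid F5. Preparative chiral SFC, or crystallisation of its 1-phenylethylammonium salt made with whichever amine enantiomer precipitates the (3R)-acid, delivers 8.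

Step 2 is the next risk: carboxylation of a hindered, lipophilic phenol may stall, and the acid may decarboxylate on work-up. The fallback sets out from 1 and comes back at 5, and carboxylates before the chain is attached. Kolbe–Schmitt carboxylation of 1 (KHCO3, CO2, 150 °C, cold acidification) gives 2,4-dihydroxy-3,6-dimethylbenzoic acid F2. Silylene formation as in step 3 gives 2,2-di-tert-butyl-7-hydroxy-5,8-dimethyl-4H-1,3,2-benzodioxasilin-4-one F3. Friedel–Crafts farnesylation of F3 with 2 (Sc(OTf)3, CH2Cl2, 0 °C) at its only free ring carbon gives 5.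

Step 1 is the third risk: O- instead of C-alkylation, dialkylation, or acid-induced cyclisation of the chain onto the phenol. The fallback sets out from 1 and comes back at 3, and makes the C–C bond by rearrangement. Mitsunobu etherification of 1 with 2 (PPh3, DIAD, THF) gives 3-{[(2E,6E)-3,7,11-trimethyldodeca-2,6,10-trien-1-yl]oxy}-2,5-dimethylphenol F1. Montmorillonite K10 (CH2Cl2, 0 °C) then moves the allyl group by a 1,3-shift to a ring carbon, which gives 3.

## Further compounds

F1 | step 1 | 3-{[(2E,6E)-3,7,11-trimethyldodeca-2,6,10-trien-1-yl]oxy}-2,5-dimethylphenol | CC(C)=CCC/C(C)=C/CC/C(C)=C/COc1cc(C)cc(O)c1C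
F2 | step 2 | 2,4-dihydroxy-3,6-dimethylbenzoic acid | Cc1cc(O)c(C)c(O)c1C(=O)O
F3 | step 2 | 2,2-di-tert-butyl-7-hydroxy-5,8-dimethyl-4H-1,3,2-benzodioxasilin-4-one | Cc1cc(O)c(C)c2O[Si](C(C)(C)C)(C(C)(C)C)OC(=O)c12
F4 | step 4 | racemic 2,2-di-tert-butyl-5,6,8-trimethyl-6-[(2E,6E)-3,7,11-trimethyldodeca-2,6,10-trien-1-yl]-6H-1,3,2-benzodioxasilin-4,7-dione | CC(C)=CCC/C(C)=C/CC/C(C)=C/CC1(C)C(=O)C(C)=C2O[Si](C(C)(C)C)(C(C)(C)C)OC(=O)C2=C1C
F5 | step 4 | racemic 6-hydroxy-2,3,5-trimethyl-4-oxo-3-[(2E,6E)-3,7,11-trimethyldodeca-2,6,10-trien-1-yl]cyclohexa-1,5-diene-1-carboxylic acid | CC(C)=CCC/C(C)=C/CC/C(C)=C/CC1(C)C(=O)C(C)=C(O)C(C(=O)O)=C1C
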